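## Retrosynthetic overview

1. Target ⇐ O-9 angeloylation and global desilylation of a protected (4E,1(10)Z)-germacradien-12,6-olide.
2. Ten-membered ring (second ring, closed last) ⇐ ring-closing metathesis forming C1=C10 from a C-1 vinyl and a C-10 isopropenyl group.
3. C7–C8 bond (joins fragments A and B, sets C-7 and C-8) ⇐ proposed chromium-catalysed asymmetric Barbier γ-allylation of a 3-(bromomethyl)butenolide with an α-PMB-oxy aldehyde.
4. Fragment A ⇐ butenolide ring (first ring) by acrylate ring-closing metathesis; C-6 by Sharpless kinetic resolution; 4E alkene by Negishi carboalumination; C-2 from (S)-epichlorohydrin.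
5. Fragment B (C-8 to C-10, C-9 stereocentre) ⇐ prenol by Sharpless epoxidation and epoxide-to-allylic-alcohol isomerisation.

Assumption: locants C-1 to C-15 follow germacrane numbering of the target (C-6 bears the lactone oxygen, C-12 is the lactone carbonyl, C-13 the exocyclic methylene); the target is (2S,6R,7R,8R,9R).

## Route

Step 1
Reactants: 1 (S)-epichlorohydrin; 2 trimethylsilylacetylene
Product: 4 (S)-1-chloro-5-(trimethylsilyl)pent-4-yn-2-ol, via lithium (trimethylsilyl)acetylide 3 (not isolated)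
Conditions: 2, n-BuLi, THF, −78 °C; BF3·OEt2; then 1, −78 °C; aq. NH4Cl
Reagents that add atoms: none
Why: BF3-promoted SN2 opening of the epoxide at its CH2 carbon by the acetylide (Yamaguchi-type alkynylation) leaves the C–O stereocentre untouched, so C-2 comes from the chiral pool.

Step 2
Reactants: 4 (S)-1-chloro-5-(trimethylsilyl)pent-4-yn-2-ol
Product: 6 (S)-6-(trimethylsilyl)hex-1-en-5-yn-3-ol, via alkynyl epoxide 5 (not isolated)
Conditions: Me3SI (4 equiv), n-BuLi (4 equiv), THF, −20 °C to rt
Reagents that add atoms: trimethylsulfonium iodide, C[S+](C)C.[I-]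
Why: Base closes the chlorohydrin to the terminal epoxide, and excess dimethylsulfonium methylide opens it at CH2 and eliminates dimethyl sulfide (one-carbon epoxide-to-allylic-alcohol homologation), with retention at the carbinol carbon.

Step 3
Reactants: 6 (S)-6-(trimethylsilyl)hex-1-en-5-yn-3-ol
Product: 7 (S)-tert-butyldimethyl{[6-(trimethylsilyl)hex-1-en-5-yn-3-yl]oxy}silane
Conditions: TBSCl, imidazole, DMF, rt
Reagents that add atoms: tert-butyldimethylsilyl chloride, CC(C)(C)[Si](C)(C)Cl
Why: Standard silylation of a secondary alcohol; the TBS ether is carried to the last step.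

Step 4
Reactants: 7 (S)-tert-butyldimethyl{[6-(trimethylsilyl)hex-1-en-5-yn-3-yl]oxy}silane
Product: 8 (S)-tert-butyl(hex-1-en-5-yn-3-yloxy)dimethylsilane
Conditions: K2CO3, MeOH, rt
Reagents that add atoms: none
Why: Methanolysis cleaves only the alkynyl C–Si bond and frees the terminal alkyne; the TBS ether is stable to these conditions.

Step 5
Reactants: 8 (S)-tert-butyl(hex-1-en-5-yn-3-yloxy)dimethylsilane; 9 acrolein
Product: 12 (4E,7S)-7-(tert-butyldimethylsilyloxy)-5-methylnona-1,4,8-trien-3-ol as a 1:1 mixture of C-3 epimers, via alkenyl(dimethyl)alane 10 (not isolated), via lithium alkenyl(butyl)dimethylaluminate 11 (not isolated)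
Conditions: Me3Al (2.5 equiv), Cp2ZrCl2 (25 mol %), CH2Cl2, 0 °C to rt; evaporate; n-BuLi, THF, −78 °C; then 9, −78 °C; aq. KNa tartrate
Reagents that add atoms: trimethylaluminium, C[Al](C)C
Why: Zirconium-catalysed syn-carboalumination (Negishi) adds Me and Al cis across the terminal alkyne with Al at the terminus, fixing the 4E trisubstituted alkene, and the derived alanate adds 1,2 to acrolein with retention of geometry; C-6 forms without control.

Step 6
Reactants: 12 (4E,7S)-7-(tert-butyldimethylsilyloxy)-5-methylnona-1,4,8-trien-3-ol (epimer mixture)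
Product: 13 (3S,4E,7S)-7-(tert-butyldimethylsilyloxy)-5-methylnona-1,4,8-trien-3-ol
Conditions: Ti(OiPr)4 (20 mol %), D-(−)-diisopropyl tartrate (30 mol %), t-BuOOH (0.6 equiv), 4 Å MS, CH2Cl2, −20 °C
Reagents that add atoms: none
Why: Sharpless kinetic resolution: with the D-(−)-tartrate the (3R)-epimer is epoxidised fast at its trisubstituted allylic alkene while the wanted (3S)-alcohol (C-6 of the target) is recovered in high ee at about 55 % conversion (yield ceiling 50 %).

Step 7
Reactants: 13 (3S,4E,7S)-7-(tert-butyldimethylsilyloxy)-5-methylnona-1,4,8-trien-3-ol; 14 2-(bromomethyl)acrylic acid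
Product: 15 (3S,4E,7S)-7-(tert-butyldimethylsilyloxy)-5-methylnona-1,4,8-trien-3-yl 2-(bromomethyl)acrylate
Conditions: 14, DCC, DMAP (5 mol %), CH2Cl2, 0 °C
Reagents that add atoms: none
Why: Steglich esterification at 0 °C with only catalytic DMAP spares the allylic bromide; no stereocentre is touched.

Step 8
Reactants: 15 (3S,4E,7S)-7-(tert-butyldimethylsilyloxy)-5-methylnona-1,4,8-trien-3-yl 2-(bromomethyl)acrylate
Product: 16 (5R)-3-(bromomethyl)-5-[(1E,4S)-4-(tert-butyldimethylsilyloxy)-2-methylhexa-1,5-dien-1-yl]furan-2(5H)-one (fragment A)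
Conditions: second-generation Hoveyda–Grubbs catalyst (5 mol %), toluene (5 mM), 80 °C
Reagents that add atoms: none
Why: Ring-closing metathesis between the C-6 vinyl group and the acrylate gives the butenolide; the distal vinyl group cannot compete because closure would put the E-trisubstituted alkene into a seven- or nine-membered ring.

Step 9
Reactants: 17 prenol (3-methylbut-2-en-1-ol)
Product: 18 (S)-(3,3-dimethyloxiran-2-yl)methanol
Conditions: Ti(OiPr)4 (5 mol %), L-(+)-diethyl tartrate (7.5 mol %), t-BuOOH, 4 Å MS, CH2Cl2, −20 °C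
Reagents that add atoms: tert-butyl hydroperoxide, CC(C)(C)OO
Why: Sharpless asymmetric epoxidation of a 3,3-disubstituted allylic alcohol; the L-(+)-tartrate gives the (2S)-epoxide, whose secondary C–O carbon becomes C-9.

Step 10
Reactants: 18 (S)-(3,3-dimethyloxiran-2-yl)methanol
Product: 19 (R)-3-methylbut-3-ene-1,2-diol
Conditions: Ti(OiPr)4 (1.2 equiv), CH2Cl2, rt; aq. tartaric acid
Reagents that add atoms: none
Why: Hydroxyl-directed, Ti(OiPr)4-promoted epoxide-to-allylic-alcohol isomerisation: the tertiary C–O bond opens and a methyl proton is lost, so the secondary C–O stereocentre is retained and the isopropenyl group appears.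

Step 11
Reactants: 19 (R)-3-methylbut-3-ene-1,2-diol
Product: 20 (4R)-2-(4-methoxyphenyl)-4-(prop-1-en-2-yl)-1,3-dioxolane (both C-2 epimers)
Conditions: 4-MeOC6H4CH(OMe)2, PPTS (cat.), CH2Cl2, rt
Reagents that add atoms: 4-methoxybenzaldehyde dimethyl acetal, COc1ccc(C(OC)OC)cc1
Why: Acid-catalysed transacetalisation ties the diol as its p-methoxybenzylidene acetal; the acetal epimers converge in the next step.

Step 12
Reactants: 20 (4R)-2-(4-methoxyphenyl)-4-(prop-1-en-2-yl)-1,3-dioxolane
Product: 21 (R)-2-[(4-methoxybenzyl)oxy]-3-methylbut-3-en-1-ol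
Conditions: i-Bu2AlH (3 equiv), CH2Cl2, −78 to 0 °C; aq. KNa tartrate
Reagents that add atoms: none
Why: Reductive acetal opening: aluminium binds the less hindered primary oxygen, so hydride delivery leaves the PMB group on the secondary oxygen and frees the primary alcohol.

Step 13
Reactants: 21 (R)-2-[(4-methoxybenzyl)oxy]-3-methylbut-3-en-1-ol
Product: 22 (R)-2-[(4-methoxybenzyl)oxy]-3-methylbut-3-enal (fragment B)
Conditions: Dess–Martin periodinane, NaHCO3, CH2Cl2, 0 °C; used at once
Reagents that add atoms: none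
Why: Buffered Dess–Martin oxidation gives the α-alkoxy β,γ-unsaturated aldehyde without epimerisation or conjugation if it is used immediately.

Step 14
Reactants: 16 (5R)-3-(bromomethyl)-5-[(1E,4S)-4-(tert-butyldimethylsilyloxy)-2-methylhexa-1,5-dien-1-yl]furan-2(5H)-one; 22 (R)-2-[(4-methoxybenzyl)oxy]-3-methylbut-3-enal
Product: 23 (4S,5R)-4-[(1R,2R)-2-(4-methoxybenzyloxy)-3-methyl-1-(triethylsilyloxy)but-3-en-1-yl]-5-[(1E,4S)-4-(tert-butyldimethylsilyloxy)-2-methylhexa-1,5-dien-1-yl]-3-methylenedihydrofuran-2(3H)-one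
Conditions: CrCl2 (10 mol %), C2-symmetric 3,6-di-tert-butyl-1,8-bis(4-isopropyl-4,5-dihydrooxazol-2-yl)-9H-carbazole (12 mol %, matched enantiomer), i-Pr2NEt (30 mol %), Mn powder (2 equiv), Et3SiCl (1.5 equiv), THF, 0 °C to rt
Reagents that add atoms: chlorotriethylsilane, CC[Si](Cl)(CC)CC
Why: Proposed new method: a ligand-controlled, chromium-catalysed Barbier-type γ-allylation that uses a chiral 5-substituted 3-(bromomethyl)butenolide as allyl donor and silylates the alkoxide in the catalytic cycle; divalent chromium (regenerated by Mn) reduces the allylic bromide to a trivalent allylchromium species bound at CH2, which adds through its ring γ-carbon (C-7) to the aldehyde in a closed Zimmerman–Traxler chair, where attack anti to the C-6 side chain gives the 6,7-trans lactone, the fixed E-like geometry of the cyclic allyl unit with the aldehyde residue equatorial gives the C-7/C-8 anti (crotylation-sense) relationship and hence the target C-8 configuration, the chelating α-OPMB group makes this the aldehyde's chelation-preferred face (matched with 9R), the carbazole bis(oxazoline) ligand is taken as whichever enantiomer reinforces this face (to be confirmed against its antipode), and Et3SiCl turns the catalyst over while capping O-8 so the C-8 alkoxide cannot translactonise to the 12,8-olide; closest known reactions are the stoichiometric zinc or indium Barbier allylation with 3-(bromomethyl)butenolides and the catalytic asymmetric Nozaki–Hiyama–Kishi-type 2-(alkoxycarbonyl)allylation with acyclic 2-(bromomethyl)acrylates.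

Step 15
Reactants: 23 (seco diene from step 14)
Product: 24 (1(10)Z,2S,4E,6R,7S,8R,9R)-2-(tert-butyldimethylsilyloxy)-9-(4-methoxybenzyloxy)-8-(triethylsilyloxy)germacra-1(10),4,11(13)-trien-12,6-olide
Conditions: second-generation Hoveyda–Grubbs catalyst (2 × 10 mol %), 1,4-benzoquinone (20 mol %), toluene (1 mM), 100 °C, argon sparge
Reagents that add atoms: none
Why: Ring-closing metathesis between the C-1 vinyl and C-10 isopropenyl groups releases ethene and closes the ten-membered ring; in a ring of this size the new trisubstituted alkene is expected to form as the ring-cis (1(10)Z) isomer, while the electron-poor exo-methylene and the 4E alkene stay out.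

Step 16
Reactants: 24 (protected macrocycle from step 15)
Product: 25 (1(10)Z,2S,4E,6R,7S,8R,9R)-2-(tert-butyldimethylsilyloxy)-9-hydroxy-8-(triethylsilyloxy)germacra-1(10),4,11(13)-trien-12,6-olide
Conditions: DDQ, CH2Cl2/aq. NaH2PO4–Na2HPO4 buffer (pH 7), 0 °C
Reagents that add atoms: none
Why: Oxidative PMB cleavage (hydride abstraction by DDQ, then hydrolysis of the oxocarbenium ion) frees only O-9; silyl ethers, lactone and alkenes are inert under buffered conditions.

Step 17
Reactants: 25 (C-9 alcohol from step 16); 26 angelic acid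
Product: 28 (1(10)Z,2S,4E,6R,7S,8R,9R)-9-angeloyloxy-2-(tert-butyldimethylsilyloxy)-8-(triethylsilyloxy)germacra-1(10),4,11(13)-trien-12,6-olide, via angelic 2,4,6-trichlorobenzoic anhydride 27 (not isolated)
Conditions: 26, 2,4,6-Cl3C6H2COCl, Et3N, toluene, rt; then 25, 80 °C
Reagents that add atoms: none
Why: Yamaguchi-type esterification through the mixed anhydride without a nucleophilic catalyst acylates the single free hydroxyl and keeps the Z geometry of the angelate (no isomerisation to tiglate).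

Step 18
Reactants: 28 (bis-silyl angelate from step 17)
Product: 29 (1(10)Z,2S,4E,6R,7R,8R,9R)-9-angeloyloxy-2,8-dihydroxygermacra-1(10),4,11(13)-trien-12,6-olide (CNP0311662.1)
Conditions: HF·pyridine, pyridine, THF, 0 °C to rt
Reagents that add atoms: none
Why: Fluoride cleaves both silyl ethers under buffered, mildly acidic conditions that spare the angelate and the α-methylene lactone and avoid O-9 to O-8 acyl migration and translactonisation.

## Compound list

1 | (S)-epichlorohydrin | ClC[C@@H]1CO1 | starting material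
2 | trimethylsilylacetylene | C#C[Si](C)(C)C | starting material
3 | lithium (trimethylsilyl)acetylide | [Li+].[C-]#C[Si](C)(C)C | intermediate
4 | (S)-1-chloro-5-(trimethylsilyl)pent-4-yn-2-ol | C[Si](C)(C)C#CC[C@H](O)CCl | intermediate
5 | (S)-trimethyl[3-(oxiran-2-yl)prop-1-yn-1-yl]silane | C[Si](C)(C)C#CC[C@H]1CO1 | intermediate
6 | (S)-6-(trimethylsilyl)hex-1-en-5-yn-3-ol | C[Si](C)(C)C#CC[C@H](O)C=C | intermediate
7 | (S)-tert-butyldimethyl{[6-(trimethylsilyl)hex-1-en-5-yn-3-yl]oxy}silane | C[Si](C)(C)C#CC[C@H](O[Si](C)(C)C(C)(C)C)C=C | intermediate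
8 | (S)-tert-butyl(hex-1-en-5-yn-3-yloxy)dimethylsilane | C#CC[C@H](O[Si](C)(C)C(C)(C)C)C=C | intermediate
9 | acrolein | C=CC=O | starting material
10 | [(1E,4S)-4-(tert-butyldimethylsilyloxy)-2-methylhexa-1,5-dien-1-yl]dimethylalane | C[Al](C)/C=C(\C)C[C@H](O[Si](C)(C)C(C)(C)C)C=C | intermediate
11 | lithium butyl[(1E,4S)-4-(tert-butyldimethylsilyloxy)-2-methylhexa-1,5-dien-1-yl]dimethylaluminate | [Li+].CCCC[Al-](C)(C)/C=C(\C)C[C@H](O[Si](C)(C)C(C)(C)C)C=C | intermediate
12 | (4E,7S)-7-(tert-butyldimethylsilyloxy)-5-methylnona-1,4,8-trien-3-ol, 1:1 mixture of C-3 epimers | C=CC(O)/C=C(\C)C[C@H](O[Si](C)(C)C(C)(C)C)C=C | intermediate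
13 | (3S,4E,7S)-7-(tert-butyldimethylsilyloxy)-5-methylnona-1,4,8-trien-3-ol | C=C[C@H](O)/C=C(\C)C[C@H](O[Si](C)(C)C(C)(C)C)C=C | intermediate
14 | 2-(bromomethyl)acrylic acid | C=C(CBr)C(=O)O | starting material
15 | (3S,4E,7S)-7-(tert-butyldimethylsilyloxy)-5-methylnona-1,4,8-trien-3-yl 2-(bromomethyl)acrylate | C=C(CBr)C(=O)O[C@@H](C=C)/C=C(\C)C[C@H](O[Si](C)(C)C(C)(C)C)C=C | intermediate
16 | (5R)-3-(bromomethyl)-5-[(1E,4S)-4-(tert-butyldimethylsilyloxy)-2-methylhexa-1,5-dien-1-yl]furan-2(5H)-one | O=C1O[C@H](/C=C(\C)C[C@H](O[Si](C)(C)C(C)(C)C)C=C)C=C1CBr | intermediate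
17 | prenol (3-methylbut-2-en-1-ol) | CC(C)=CCO | starting material
18 | (S)-(3,3-dimethyloxiran-2-yl)methanol | OC[C@@H]1OC1(C)C | intermediate
19 | (R)-3-methylbut-3-ene-1,2-diol | OC[C@H](O)C(C)=C | intermediate
20 | (4R)-2-(4-methoxyphenyl)-4-(prop-1-en-2-yl)-1,3-dioxolane, both C-2 epimers | COc1ccc(cc1)C1OC[C@H](O1)C(C)=C | intermediate
21 | (R)-2-[(4-methoxybenzyl)oxy]-3-methylbut-3-en-1-ol | OC[C@H](OCc1ccc(OC)cc1)C(C)=C | intermediate
22 | (R)-2-[(4-methoxybenzyl)oxy]-3-methylbut-3-enal | O=C[C@H](OCc1ccc(OC)cc1)C(C)=C | intermediate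
23 | (4S,5R)-4-[(1R,2R)-2-(4-methoxybenzyloxy)-3-methyl-1-(triethylsilyloxy)but-3-en-1-yl]-5-[(1E,4S)-4-(tert-butyldimethylsilyloxy)-2-methylhexa-1,5-dien-1-yl]-3-methylenedihydrofuran-2(3H)-one | C=C1C(=O)O[C@H](/C=C(\C)C[C@H](O[Si](C)(C)C(C)(C)C)C=C)[C@H]1[C@@H](O[Si](CC)(CC)CC)[C@H](OCc2ccc(OC)cc2)C(C)=C | intermediate
24 | (1(10)Z,2S,4E,6R,7S,8R,9R)-2-(tert-butyldimethylsilyloxy)-9-(4-methoxybenzyloxy)-8-(triethylsilyloxy)germacra-1(10),4,11(13)-trien-12,6-olide | C=C1C(=O)O[C@@H]2/C=C(\C)C[C@H](O[Si](C)(C)C(C)(C)C)/C=C(/C)[C@@H](OCc3ccc(OC)cc3)[C@H](O[Si](CC)(CC)CC)[C@@H]12 | intermediate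
25 | (1(10)Z,2S,4E,6R,7S,8R,9R)-2-(tert-butyldimethylsilyloxy)-9-hydroxy-8-(triethylsilyloxy)germacra-1(10),4,11(13)-trien-12,6-olide | C=C1C(=O)O[C@@H]2/C=C(\C)C[C@H](O[Si](C)(C)C(C)(C)C)/C=C(/C)[C@@H](O)[C@H](O[Si](CC)(CC)CC)[C@@H]12 | intermediate
26 | angelic acid, (Z)-2-methylbut-2-enoic acid | C/C=C(/C)C(=O)O | starting material
27 | angelic 2,4,6-trichlorobenzoic anhydride | C/C=C(/C)C(=O)OC(=O)c1c(Cl)cc(Cl)cc1Cl | intermediate
28 | (1(10)Z,2S,4E,6R,7S,8R,9R)-9-angeloyloxy-2-(tert-butyldimethylsilyloxy)-8-(triethylsilyloxy)germacra-1(10),4,11(13)-trien-12,6-olide | C=C1C(=O)O[C@@H]2/C=C(\C)C[C@H](O[Si](C)(C)C(C)(C)C)/C=C(/C)[C@@H](OC(=O)/C(C)=C\C)[C@H](O[Si](CC)(CC)CC)[C@@H]12 | intermediate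
29 | (1(10)Z,2S,4E,6R,7R,8R,9R)-9-angeloyloxy-2,8-dihydroxygermacra-1(10),4,11(13)-trien-12,6-olide (CNP0311662.1) | C=C1C(=O)O[C@@H]2/C=C(\C)C[C@H](O)/C=C(/C)[C@@H](OC(=O)/C(C)=C\C)[C@H](O)[C@@H]12 | target

## Step count and risk

Total steps: 18. Longest linear sequence: 13 (steps 1–8, then 14–18); fragment B takes 5 steps (9–13).

Steps most likely to fail:

1. Step 14 (proposed new method). Risks are ring-opening elimination of the butenolide-derived allylchromium species, slow turnover with the bulky silyl chloride, and decomposition of the labile aldehyde. The fallback uses known chemistry and sets out from 16 and 22. Zinc dust in THF/saturated aq. NH4Cl at rt (the established, substrate-controlled zinc Barbier allylation with 3-(bromomethyl)butenolides, proceeding through the same chair) gives the free C-8 alcohol F1. F1 is silylated at once with Et3SiOTf and 2,6-lutidine in CH2Cl2 at −78 °C, and the route is rejoined at 23.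

2. Step 15 (macrocyclic ring-closing metathesis). Risks are the hindered 1,1-disubstituted alkene, two allylic oxygen substituents, ring strain, dimerisation and an uncertain E/Z outcome. The fallback sets out from 23 and moves the ring closure to the very end, on the unprotected seco compound where free hydroxyls replace three bulky protecting groups. DDQ in buffered CH2Cl2 gives the seco C-9 alcohol F2. Acylation with 26 through anhydride 27 (as in step 17) gives the seco angelate F3. HF·pyridine gives the seco diol F4. Ring-closing metathesis of F4 with the second-generation Hoveyda–Grubbs catalyst in dilute toluene then comes back to the route at 29.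

3. Step 17 (angeloylation). Risks are the hindered O-9 flanked by the O-8 silyl ether, and angelate-to-tiglate isomerisation. The fallback builds the Z alkene on the molecule instead of transferring preformed angelic acid, and sets out from 25. Commercial methyl 2-[bis(2,2,2-trifluoroethoxy)phosphoryl]propanoate is hydrolysed with LiOH to the phosphonopropanoic acid F5. DCC/DMAP coupling of F5 with 25 gives the phosphonate ester F6. Still–Gennari olefination of F6 (KN(SiMe3)2, 18-crown-6, THF, −78 °C, then acetaldehyde) gives the Z-2-methylbut-2-enoate and comes back to the route at 28.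

## Further compounds

F1 | step 14 | (4R,5R)-4-[(1R,2R)-1-hydroxy-2-(4-methoxybenzyloxy)-3-methylbut-3-en-1-yl]-5-[(1E,4S)-4-(tert-butyldimethylsilyloxy)-2-methylhexa-1,5-dien-1-yl]-3-methylenedihydrofuran-2(3H)-one | C=C1C(=O)O[C@H](/C=C(\C)C[C@H](O[Si](C)(C)C(C)(C)C)C=C)[C@H]1[C@@H](O)[C@H](OCc2ccc(OC)cc2)C(C)=C
F2 | step 15 | (4S,5R)-4-[(1R,2R)-2-hydroxy-3-methyl-1-(triethylsilyloxy)but-3-en-1-yl]-5-[(1E,4S)-4-(tert-butyldimethylsilyloxy)-2-methylhexa-1,5-dien-1-yl]-3-methylenedihydrofuran-2(3H)-one | C=C1C(=O)O[C@H](/C=C(\C)C[C@H](O[Si](C)(C)C(C)(C)C)C=C)[C@H]1[C@@H](O[Si](CC)(CC)CC)[C@H](O)C(C)=C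
F3 | step 15 | (4S,5R)-4-[(1R,2R)-2-angeloyloxy-3-methyl-1-(triethylsilyloxy)but-3-en-1-yl]-5-[(1E,4S)-4-(tert-butyldimethylsilyloxy)-2-methylhexa-1,5-dien-1-yl]-3-methylenedihydrofuran-2(3H)-one | C=C1C(=O)O[C@H](/C=C(\C)C[C@H](O[Si](C)(C)C(C)(C)C)C=C)[C@H]1[C@@H](O[Si](CC)(CC)CC)[C@H](OC(=O)/C(C)=C\C)C(C)=C
F4 | step 15 | (4R,5R)-4-[(1R,2R)-2-angeloyloxy-1-hydroxy-3-methylbut-3-en-1-yl]-5-[(1E,4S)-4-hydroxy-2-methylhexa-1,5-dien-1-yl]-3-methylenedihydrofuran-2(3H)-one | C=C1C(=O)O[C@H](/C=C(\C)C[C@H](O)C=C)[C@H]1[C@@H](O)[C@H](OC(=O)/C(C)=C\C)C(C)=C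
F5 | step 17 | 2-[bis(2,2,2-trifluoroethoxy)phosphoryl]propanoic acid (racemic) | CC(C(=O)O)P(=O)(OCC(F)(F)F)OCC(F)(F)F
F6 | step 17 | (1(10)Z,2S,4E,6R,7S,8R,9R)-9-{2-[bis(2,2,2-trifluoroethoxy)phosphoryl]propanoyloxy}-2-(tert-butyldimethylsilyloxy)-8-(triethylsilyloxy)germacra-1(10),4,11(13)-trien-12,6-olide (both epimers at the phosphonate carbon) | C=C1C(=O)O[C@@H]2/C=C(\C)C[C@H](O[Si](C)(C)C(C)(C)C)/C=C(/C)[C@@H](OC(=O)C(C)P(=O)(OCC(F)(F)F)OCC(F)(F)F)[C@H](O[Si](CC)(CC)CC)[C@@H]12
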